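**Retrosynthetic overview** (locants are those of the target's bicyclo[3.2.1]octane: C1 prenyl bridgehead, C2 ketone, C3 acyl carbon, C4 enol carbon, C5 methyl bridgehead, C6 CH, C7 CH2, C8 bridging ketone; the same locants are used for the arene carbons that become them)

- Target 19 ⇐ O-demethylation at C4 and exo hydrogenation of C6=C7 ⇐ dienedione 17 ⇐ epoxidation of the isopropylidene and acid-triggered fragmentation that breaks C2–C7 ⇐ tricyclo[3.2.1.0(2,7)]octenone 15.
- 15 ⇐ aryl 2-methylbut-3-yn-2-yl ether 12, by a dearomatising [3,3] shift (C1–C7) followed by an intramolecular Diels–Alder reaction (C5–C6 and the temporary C2–C7 bond).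
- Feature used: the six-membered ring C1–C2–C3–C4–C5–C8 has the oxygen and acyl pattern of a dearomatised acylphloroglucinol; C7–C6 bridges its 1,3-related carbons C1 and C5, and C6 bears the CMe2(OH) carbon, so C7, C6 and that carbon are the three skeletal carbons of a 2-methylbut-3-yn-2-yl group that once sat on the C2 oxygen.
- 12 ⇐ 2-methylphloroglucinol 1: C-acylation, then the three hydroxyls are told apart in the order para (silyl), unhindered ortho (tertiary propargyl ether, which after semihydrogenation and Claisen shift becomes the C1 prenyl group), hindered ortho (methyl); the propargyl ether is then installed a second time on the freed C2 hydroxyl.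
- Ring order: arene ring (bought) → five-membered ring C1–C7–C6–C5–C8 and cyclopropane C1–C2–C7 together in step 9 → cyclopropane opened again in step 11.

Key step: step 9

**Remarks on the chemistry (assumptions)**

- 19 is an enolised β-triketone; the target SMILES shows one tautomer, and the route delivers the tautomeric compound that this drawing represents.
- The sense of induction of the N,N'-dioxide ligand on this substrate cannot be predicted from the naphthyl ether cases. The ligand enantiomer that leads to 15 is to be fixed in a trial run; both are available from (S)- and (R)-pipecolic acid.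
- PiPr2 means C2-symmetric 1,1'-(propane-1,3-diyl)bis[N-(2,6-diisopropylphenyl)piperidine-2-carboxamide 1-oxide].

**Route**

Step 1
Reactants: 1 2-methylphloroglucinol; 2 isobutyryl chloride
Product: 3 1-(2,4,6-trihydroxy-3-methylphenyl)-2-methylpropan-1-one
Conditions: AlCl3 (3.5 equiv), PhNO2, 60 °C; aq. HCl work-up
Reagents that add atoms: none
Why: Friedel–Crafts acylation of the electron-rich arene at one of its two equivalent free positions; the chelated aryl ketone that forms is deactivated toward a second acylation.

Step 2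
Reactants: 3 1-(2,4,6-trihydroxy-3-methylphenyl)-2-methylpropan-1-one
Product: 4 1-[2,6-dihydroxy-3-methyl-4-(triisopropylsilyloxy)phenyl]-2-methylpropan-1-one
Conditions: TIPSCl (1.05 equiv), imidazole, DMF, 0 °C
Reagents that add atoms: chlorotri(propan-2-yl)silane (TIPSCl), CC(C)[Si](Cl)(C(C)C)C(C)C
Why: Silylation should pick the hydroxyl para to the ketone (on C8), the most acidic one and the only one never engaged in the hydrogen bond to the carbonyl group, so one equivalent of the bulky silyl chloride caps it first.

Step 3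
Reactants: 4 1-[2,6-dihydroxy-3-methyl-4-(triisopropylsilyloxy)phenyl]-2-methylpropan-1-one; 5 2-methylbut-3-yn-2-ol
Product: 6 1-[2-hydroxy-3-methyl-6-(2-methylbut-3-yn-2-yloxy)-4-(triisopropylsilyloxy)phenyl]-2-methylpropan-1-one
Conditions: 5 (1.3 equiv), (CF3CO)2O, DBU, MeCN, −5 °C; then 4, DBU, CuCl2·2H2O (1 mol %), MeCN, 0 °C
Reagents that add atoms: none
Why: Copper-catalysed propargylic etherification of a phenol with a tertiary propargyl trifluoroacetate (through a copper acetylide that ionises to an allenylidene-type electrophile); the bulky electrophile should take the ortho hydroxyl next to unsubstituted C1, which is less hindered and more acidic than the one next to the methyl group, and the latter then stays locked in the hydrogen bond to the ketone.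

Step 4
Reactants: 6 1-[2-hydroxy-3-methyl-6-(2-methylbut-3-yn-2-yloxy)-4-(triisopropylsilyloxy)phenyl]-2-methylpropan-1-one
Product: 7 1-[2-methoxy-3-methyl-6-(2-methylbut-3-yn-2-yloxy)-4-(triisopropylsilyloxy)phenyl]-2-methylpropan-1-one
Conditions: MeI (excess), K2CO3, acetone, 50 °C
Reagents that add atoms: iodomethane, CI
Why: Williamson methylation of the remaining chelated phenol (the C4 oxygen) under carbonate conditions that leave the silyl ether, the tertiary ether and the alkyne C–H untouched.

Step 5
Reactants: 7 1-[2-methoxy-3-methyl-6-(2-methylbut-3-yn-2-yloxy)-4-(triisopropylsilyloxy)phenyl]-2-methylpropan-1-one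
Product: 8 1-[2-methoxy-3-methyl-6-(2-methylbut-3-en-2-yloxy)-4-(triisopropylsilyloxy)phenyl]-2-methylpropan-1-one
Conditions: H2 (1 atm), Pd/CaCO3 poisoned with Pb(OAc)2 (Lindlar catalyst), quinoline, EtOAc, rt
Reagents that add atoms: none
Why: Lindlar semihydrogenation should stop at the alkene because the poisoned palladium surface binds the terminal alkyne far more strongly than the 1,1-dimethylallyl ether that results.

Step 6
Reactants: 8 1-[2-methoxy-3-methyl-6-(2-methylbut-3-en-2-yloxy)-4-(triisopropylsilyloxy)phenyl]-2-methylpropan-1-one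
Product: 10 1-[2-hydroxy-6-methoxy-5-methyl-3-(3-methylbut-2-en-1-yl)-4-(triisopropylsilyloxy)phenyl]-2-methylpropan-1-one, via ortho-dienone 9 (not isolated)
Conditions: PhNEt2, 130 °C
Reagents that add atoms: none
Why: Aromatic Claisen rearrangement of the aryl 1,1-dimethylallyl ether: the [3,3] shift can end only at C1, the one free ortho carbon, it turns the tertiary allyl group into a prenyl group, and dienone 9 enolises to the hydrogen-bonded phenol.

Step 7
Reactants: 10 1-[2-hydroxy-6-methoxy-5-methyl-3-(3-methylbut-2-en-1-yl)-4-(triisopropylsilyloxy)phenyl]-2-methylpropan-1-one; 5 2-methylbut-3-yn-2-ol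
Product: 11 1-[2-methoxy-3-methyl-5-(3-methylbut-2-en-1-yl)-6-(2-methylbut-3-yn-2-yloxy)-4-(triisopropylsilyloxy)phenyl]-2-methylpropan-1-one
Conditions: 5 (2 equiv), (CF3CO)2O, DBU, MeCN, −5 °C; then 10, DBU, CuCl2·2H2O (5 mol %), MeCN, 0 °C to rt
Reagents that add atoms: none
Why: The same copper-catalysed propargylic etherification, now with no choice of site since only the C2 hydroxyl is free; the low temperature keeps the product far below the onset of its own thermal Claisen shift.

Step 8
Reactants: 11 1-[2-methoxy-3-methyl-5-(3-methylbut-2-en-1-yl)-6-(2-methylbut-3-yn-2-yloxy)-4-(triisopropylsilyloxy)phenyl]-2-methylpropan-1-one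
Product: 12 1-[4-hydroxy-2-methoxy-3-methyl-5-(3-methylbut-2-en-1-yl)-6-(2-methylbut-3-yn-2-yloxy)phenyl]-2-methylpropan-1-one
Conditions: TBAF (1.1 equiv), AcOH (1.1 equiv), THF, 0 °C
Reagents that add atoms: none
Why: Fluoride cleaves the aryl silyl ether selectively, and the acetic acid buffer keeps the liberated phenoxide from acting as a base on the propargyl ether or the ketone.

Step 9
Reactants: 12 1-[4-hydroxy-2-methoxy-3-methyl-5-(3-methylbut-2-en-1-yl)-6-(2-methylbut-3-yn-2-yloxy)phenyl]-2-methylpropan-1-one
Product: 15 (1S,2S,5R,7R)-2-hydroxy-4-methoxy-5-methyl-1-(3-methylbut-2-en-1-yl)-3-(2-methylpropanoyl)-6-(propan-2-ylidene)tricyclo[3.2.1.0(2,7)]oct-3-en-8-one, via allenyl dienone 13 (not isolated), via enol tautomer 14 (not isolated)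
Conditions: Co(OTf)2 (divalent cobalt, 10 mol %), PiPr2 (11 mol %; the enantiomer that leads to 15), ClCH2CH2Cl, 40 °C, then 60 °C
Reagents that add atoms: none
Why: Proposed new method: Co(OTf)2 held in the chiral N,N'-dioxide pocket is expected to chelate the ether oxygen on C2 and the isobutyryl oxygen of 12, which weakens the O–CMe2 bond and turns the alkyne toward C1, so that a suprafacial [3,3] shift bonds the alkyne terminus C7 to C1 and gives allenyl dienone 13; the closest known reactions are the N,N'-dioxide/cobalt-catalysed enantioselective dearomative propargyl Claisen rearrangement of chelating naphthyl ethers and the thermal Claisen/intramolecular Diels–Alder cascade of 2,6-disubstituted aryl propargyl ethers. Proton transfer from O8 to O2 along the vinylogous acid converts 13 into 14, and the C2=C3–C4=C5 diene of 14 then adds to the C7=C6 bond of the allene in a concerted [4+2] cycloaddition. As the two components are joined only through C1, this single event closes the cyclopropane C1–C2–C7 (new bond C7–C2, three-membered exo closure) and the five-membered ring C1–C7–C6–C5–C8 (new bond C6–C5, five-membered exo closure), the C2–C3–C4–C5–C6–C7 ring of the cycloaddition being their common envelope. C1 is set in the [3,3] shift by the ligand, which leaves one face of the chelated arene open to the alkyne, and C2, C5 and C7 follow from C1 because the allene can only reach the diene face on which it sits. The step needs migration to C1 and not to acyl-bearing C3 (the chelate places the propargyl group on the C1 side and a shift to C3 can only revert), one arene face (ligand), and cycloaddition through the C2-to-C5 diene of 14 instead of the C3-to-C8 diene of 13 (14 is the hydrogen-bonded, conjugated enol and its adduct keeps the acyl group in conjugation). Because C1 becomes quaternary the dienone has no route back to an arene or on to a chromene, so the cycloaddition is its only outlet.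

Step 10
Reactants: 15 (1S,2S,5R,7R)-2-hydroxy-4-methoxy-5-methyl-1-(3-methylbut-2-en-1-yl)-3-(2-methylpropanoyl)-6-(propan-2-ylidene)tricyclo[3.2.1.0(2,7)]oct-3-en-8-one
Product: 16 (1S,2S,5S,6R,7R)-2-hydroxy-4-methoxy-3',3',5-trimethyl-1-(3-methylbut-2-en-1-yl)-3-(2-methylpropanoyl)spiro[tricyclo[3.2.1.0(2,7)]oct-3-ene-6,2'-oxiran]-8-one (epoxide oxygen on the exo face of C6, the side of C8)
Conditions: DMDO (1.05 equiv), acetone/CH2Cl2, −40 to −20 °C; evaporated cold and used as the crude residue
Reagents that add atoms: dimethyldioxirane (DMDO), CC1(C)OO1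
Why: Epoxidation by the electrophilic dioxirane under neutral conditions should select the tetrasubstituted isopropylidene, whose π bond is raised by overlap with the oxygen-bearing C2–C7 cyclopropane bond, over the trisubstituted prenyl alkene and the acyl-deactivated enol ether, and should reach C6 from the exo face next to C8 because the C2–C3–C4 bridge covers the endo face.

Step 11
Reactants: 16 (1S,2S,5S,6R,7R)-2-hydroxy-4-methoxy-3',3',5-trimethyl-1-(3-methylbut-2-en-1-yl)-3-(2-methylpropanoyl)spiro[tricyclo[3.2.1.0(2,7)]oct-3-ene-6,2'-oxiran]-8-one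
Product: 17 (1R,5R)-6-(2-hydroxypropan-2-yl)-4-methoxy-5-methyl-1-(3-methylbut-2-en-1-yl)-3-(2-methylpropanoyl)bicyclo[3.2.1]octa-3,6-diene-2,8-dione
Conditions: BF3·OEt2 (0.2 equiv), CH2Cl2, −78 °C; Et3N quench
Reagents that add atoms: none
Why: Grob-type fragmentation in which BF3 activates the epoxide, the C2 hydroxyl pushes, the C2–C7 cyclopropane bond (antiperiplanar to the exo C6–O bond) breaks, and the C6=C7 alkene, the C2 ketone and the tertiary alcohol appear together without touching C1 or C5; an acid is used since a base would open the β-hydroxy ketone C2(OH)–C1–C8=O in the retro-aldol sense, and the other epoxide epimer would give the same product.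

Step 12
Reactants: 17 (1R,5R)-6-(2-hydroxypropan-2-yl)-4-methoxy-5-methyl-1-(3-methylbut-2-en-1-yl)-3-(2-methylpropanoyl)bicyclo[3.2.1]octa-3,6-diene-2,8-dione
Product: 18 (1R,5R,6S)-6-(2-hydroxypropan-2-yl)-4-methoxy-5-methyl-1-(3-methylbut-2-en-1-yl)-3-(2-methylpropanoyl)bicyclo[3.2.1]oct-3-ene-2,8-dione
Conditions: H2 (50 bar), [Rh(nbd)(dppb)]BF4 (5 mol %; nbd = norbornadiene, dppb = 1,4-bis(diphenylphosphino)butane), CH2Cl2, rt
Reagents that add atoms: none
Why: Hydroxyl-directed hydrogenation with a cationic rhodium diphosphine catalyst, which reduces a trisubstituted alkene only when a neighbouring hydroxyl holds the metal and so should spare the prenyl group; the metal can reach C6=C7 only from the exo face next to C8, since the C2–C3–C4 bridge blocks the endo face, so hydrogen adds exo and the 2-hydroxypropan-2-yl group ends endo, which sets C6 as S.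

Step 13
Reactants: 18 (1R,5R,6S)-6-(2-hydroxypropan-2-yl)-4-methoxy-5-methyl-1-(3-methylbut-2-en-1-yl)-3-(2-methylpropanoyl)bicyclo[3.2.1]oct-3-ene-2,8-dione
Product: 19 (1R,5R,6S)-4-hydroxy-6-(2-hydroxypropan-2-yl)-5-methyl-1-(3-methylbut-2-en-1-yl)-3-(2-methylpropanoyl)bicyclo[3.2.1]oct-3-ene-2,8-dione
Conditions: LiCl (5 equiv), DMSO, 120 °C; then aq. HCl to pH 3, 0 °C
Reagents that add atoms: none
Why: Krapcho-type SN2 demethylation in which chloride attacks the methyl group of the doubly activated vinylogous ester and releases the stabilised triketone enolate, under conditions not basic enough for retro-Claisen cleavage at C1 and without effect on C1, C5 or C6.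

**Compound list**

1 | 2-methylphloroglucinol (2-methylbenzene-1,3,5-triol) | Cc1c(O)cc(O)cc1O | starting material
2 | isobutyryl chloride (2-methylpropanoyl chloride) | CC(C)C(=O)Cl | starting material
3 | 1-(2,4,6-trihydroxy-3-methylphenyl)-2-methylpropan-1-one | CC(C)C(=O)c1c(O)cc(O)c(C)c1O | intermediate
4 | 1-[2,6-dihydroxy-3-methyl-4-(triisopropylsilyloxy)phenyl]-2-methylpropan-1-one | CC(C)C(=O)c1c(O)cc(O[Si](C(C)C)(C(C)C)C(C)C)c(C)c1O | intermediate
5 | 2-methylbut-3-yn-2-ol | CC(C)(O)C#C | starting material
6 | 1-[2-hydroxy-3-methyl-6-(2-methylbut-3-yn-2-yloxy)-4-(triisopropylsilyloxy)phenyl]-2-methylpropan-1-one | CC(C)C(=O)c1c(OC(C)(C)C#C)cc(O[Si](C(C)C)(C(C)C)C(C)C)c(C)c1O | intermediate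
7 | 1-[2-methoxy-3-methyl-6-(2-methylbut-3-yn-2-yloxy)-4-(triisopropylsilyloxy)phenyl]-2-methylpropan-1-one | CC(C)C(=O)c1c(OC(C)(C)C#C)cc(O[Si](C(C)C)(C(C)C)C(C)C)c(C)c1OC | intermediate
8 | 1-[2-methoxy-3-methyl-6-(2-methylbut-3-en-2-yloxy)-4-(triisopropylsilyloxy)phenyl]-2-methylpropan-1-one | CC(C)C(=O)c1c(OC(C)(C)C=C)cc(O[Si](C(C)C)(C(C)C)C(C)C)c(C)c1OC | intermediate
9 | 3-methoxy-4-methyl-6-(3-methylbut-2-en-1-yl)-2-(2-methylpropanoyl)-5-(triisopropylsilyloxy)cyclohexa-2,4-dien-1-one (racemic at C6; not isolated) | CC(C)=CCC1C(=O)C(C(=O)C(C)C)=C(OC)C(C)=C1O[Si](C(C)C)(C(C)C)C(C)C | intermediate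
10 | 1-[2-hydroxy-6-methoxy-5-methyl-3-(3-methylbut-2-en-1-yl)-4-(triisopropylsilyloxy)phenyl]-2-methylpropan-1-one | CC(C)=CCc1c(O[Si](C(C)C)(C(C)C)C(C)C)c(C)c(OC)c(C(=O)C(C)C)c1O | intermediate
11 | 1-[2-methoxy-3-methyl-5-(3-methylbut-2-en-1-yl)-6-(2-methylbut-3-yn-2-yloxy)-4-(triisopropylsilyloxy)phenyl]-2-methylpropan-1-one | CC(C)=CCc1c(O[Si](C(C)C)(C(C)C)C(C)C)c(C)c(OC)c(C(=O)C(C)C)c1OC(C)(C)C#C | intermediate
12 | 1-[4-hydroxy-2-methoxy-3-methyl-5-(3-methylbut-2-en-1-yl)-6-(2-methylbut-3-yn-2-yloxy)phenyl]-2-methylpropan-1-one | CC(C)=CCc1c(O)c(C)c(OC)c(C(=O)C(C)C)c1OC(C)(C)C#C | intermediate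
13 | (6R)-5-hydroxy-3-methoxy-4-methyl-6-(3-methylbuta-1,2-dien-1-yl)-6-(3-methylbut-2-en-1-yl)-2-(2-methylpropanoyl)cyclohexa-2,4-dien-1-one (not isolated) | CC(C)=CC[C@]1(C=C=C(C)C)C(=O)C(C(=O)C(C)C)=C(OC)C(C)=C1O | intermediate
14 | (6S)-5-hydroxy-3-methoxy-2-methyl-6-(3-methylbuta-1,2-dien-1-yl)-6-(3-methylbut-2-en-1-yl)-4-(2-methylpropanoyl)cyclohexa-2,4-dien-1-one (not isolated) | CC(C)=CC[C@]1(C=C=C(C)C)C(O)=C(C(=O)C(C)C)C(OC)=C(C)C1=O | intermediate
15 | (1S,2S,5R,7R)-2-hydroxy-4-methoxy-5-methyl-1-(3-methylbut-2-en-1-yl)-3-(2-methylpropanoyl)-6-(propan-2-ylidene)tricyclo[3.2.1.0(2,7)]oct-3-en-8-one | CC(C)=CC[C@@]12[C@H]3C(=C(C)C)[C@@](C)(C1=O)C(OC)=C(C(=O)C(C)C)[C@@]23O | intermediate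
16 | (1S,2S,5S,6R,7R)-2-hydroxy-4-methoxy-3',3',5-trimethyl-1-(3-methylbut-2-en-1-yl)-3-(2-methylpropanoyl)spiro[tricyclo[3.2.1.0(2,7)]oct-3-ene-6,2'-oxiran]-8-one | CC(C)=CC[C@@]12[C@H]3[C@@]4(OC4(C)C)[C@@](C)(C1=O)C(OC)=C(C(=O)C(C)C)[C@@]23O | intermediate
17 | (1R,5R)-6-(2-hydroxypropan-2-yl)-4-methoxy-5-methyl-1-(3-methylbut-2-en-1-yl)-3-(2-methylpropanoyl)bicyclo[3.2.1]octa-3,6-diene-2,8-dione | CC(C)=CC[C@@]12C=C(C(C)(C)O)[C@@](C)(C1=O)C(OC)=C(C(=O)C(C)C)C2=O | intermediate
18 | (1R,5R,6S)-6-(2-hydroxypropan-2-yl)-4-methoxy-5-methyl-1-(3-methylbut-2-en-1-yl)-3-(2-methylpropanoyl)bicyclo[3.2.1]oct-3-ene-2,8-dione | CC(C)=CC[C@@]12C[C@H](C(C)(C)O)[C@@](C)(C1=O)C(OC)=C(C(=O)C(C)C)C2=O | intermediate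
19 | (1R,5R,6S)-4-hydroxy-6-(2-hydroxypropan-2-yl)-5-methyl-1-(3-methylbut-2-en-1-yl)-3-(2-methylpropanoyl)bicyclo[3.2.1]oct-3-ene-2,8-dione | CC(C)=CC[C@@]12C[C@H](C(C)(C)O)[C@@](C)(C1=O)C(O)=C(C(=O)C(C)C)C2=O | target

**Step count**

Total: 13 steps. Longest linear sequence: 13 steps (1 to 19).

**Steps most likely to fail, with fallbacks**

Step 9 (proposed new method). Four processes may spoil it:
- ionisation of the tertiary propargylic C–O bond by the Lewis acid, with loss of the propargyl group;
- capture of the cobalt by the enolised β-diketone of 14, so that the catalyst does not turn over;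
- poor discrimination of the two arene faces;
- cycloaddition through the C3-to-C8 diene of 13.

Fallback: from 12 the cascade would be run without metal (toluene or o-dichlorobenzene, 120–140 °C). This is the known thermal propargyl Claisen/intramolecular Diels–Alder sequence of 2,6-disubstituted aryl propargyl ethers. It should pass through 13 and 14 together with their mirror images, the (6S)-allenyl dienone F1 and the (6R)-enol tautomer F2. It should give the racemic tricycle, that is 15 together with its enantiomer, the (1R,2R,5S,7S)-tricycle F3. Preparative HPLC on a chiral stationary phase (amylose tris(3,5-dimethylphenylcarbamate)) would separate 15 from F3, and the route is rejoined at 15.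

Step 7. The hydroxyl on C2 of 10 is chelated to the ketone and flanked by the prenyl group, so etherification with a tertiary electrophile may be slow. Elimination of the activated alcohol to the enyne may then consume the reagent.

Fallback: the ether is kept where it was made at the unhindered stage and the prenyl group is brought in by C-alkylation instead. From 7 the silyl group would be removed (TBAF, AcOH, THF, 0 °C) to give 1-[4-hydroxy-2-methoxy-3-methyl-6-(2-methylbut-3-yn-2-yloxy)phenyl]-2-methylpropan-1-one F4. Its sodium phenoxide (NaH, toluene, rt to 50 °C) would be alkylated at the free ortho carbon C1 with prenyl bromide (1-bromo-3-methylbut-2-ene), the classical ortho C-alkylation of phenoxides in a non-polar solvent. Enolisation gives 12, where the route is rejoined; steps 5 to 8 are then not needed.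

Step 12. The C6=C7 alkene lies between two quaternary bridgeheads and a tertiary carbinol, so directed hydrogenation may stall. Under more forcing conditions the prenyl alkene may be reduced as well, or hydrogen may be delivered to the endo face.

Fallback: from 17 the C6=C7 bond would be reduced with diimide, generated from 2-nitrobenzenesulfonyl hydrazide and Et3N in CH2Cl2 at room temperature. This concerted, metal-free syn transfer selects by ring strain and steric access instead of by hydroxyl coordination. The strained bicyclic alkene should therefore react before the acyclic prenyl alkene, again from the exo face, giving 18 directly, where the route is rejoined. No compound outside the list is made (F0).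

**Further compounds**

F1 | step 9 | (6S)-5-hydroxy-3-methoxy-4-methyl-6-(3-methylbuta-1,2-dien-1-yl)-6-(3-methylbut-2-en-1-yl)-2-(2-methylpropanoyl)cyclohexa-2,4-dien-1-one | CC(C)=CC[C@@]1(C=C=C(C)C)C(=O)C(C(=O)C(C)C)=C(OC)C(C)=C1O
F2 | step 9 | (6R)-5-hydroxy-3-methoxy-2-methyl-6-(3-methylbuta-1,2-dien-1-yl)-6-(3-methylbut-2-en-1-yl)-4-(2-methylpropanoyl)cyclohexa-2,4-dien-1-one | CC(C)=CC[C@@]1(C=C=C(C)C)C(O)=C(C(=O)C(C)C)C(OC)=C(C)C1=O
F3 | step 9 | (1R,2R,5S,7S)-2-hydroxy-4-methoxy-5-methyl-1-(3-methylbut-2-en-1-yl)-3-(2-methylpropanoyl)-6-(propan-2-ylidene)tricyclo[3.2.1.0(2,7)]oct-3-en-8-one | CC(C)=CC[C@]12[C@@H]3C(=C(C)C)[C@](C)(C1=O)C(OC)=C(C(=O)C(C)C)[C@]23O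
F4 | step 7 | 1-[4-hydroxy-2-methoxy-3-methyl-6-(2-methylbut-3-yn-2-yloxy)phenyl]-2-methylpropan-1-one | CC(C)C(=O)c1c(OC(C)(C)C#C)cc(O)c(C)c1OC
F0 | step 12 | none | none
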